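Amounts first: the flask holds 0.30 M of each mirror-image substrate, 0.300 M of solid reagent and 1.5 mM of precatalyst, and we count substrates and products as fractions of the substrate charged.

the same everywhere: left-handed substrate 0.30 M; right-handed substrate 0.30 M

| charge | solid reagent | precatalyst | remark | time |
|---|---|---|---|---|
| maple | 0.20 M | 1.5 mM | run made earlier |  |
| elm | 0.45 M | 1.5 mM | run made earlier |  |
| birch | 0.30 M | 2.2 mM | run made earlier |  |
| flask | 0.300 M | 1.5 mM |  | 10 h |

- maple (time / h: right-handed substrate / %, left-handed substrate / %, left-handed product / %): 0.500: 50.2, 49.8, 0; 1.50: 49.9, 48.8, 1.0; 3.00: 50.7, 48.0, 0.9; 4.00: 49.6, 47.5, 2.6; 6.00: 48.9, 44.7, 5.3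
- elm (time / h: right-handed substrate / %, left-handed substrate / %, left-handed product / %): 1.33: 49.4, 51.0, 0; 2.50: 49.8, 48.8, 0.4; 4.00: 50.0, 47.5, 2.4; 5.00: 49.8, 47.1, 4.9; 6.00: 48.9, 44.5, 5.7
- birch (time / h: right-handed substrate / %, left-handed substrate / %, left-handed product / %): 0.500: 50.3, 50.7, 0.7; 1.50: 50.6, 49.7, 0.1; 3.00: 50.1, 48.7, 1.7; 4.00: 49.7, 45.9, 3.2; 6.00: 48.7, 42.8, 7.5

(standard deviation of a reading: 0.5 percentage points)

1. whether the excess of right-handed substrate over left-handed substrate among what is left of the two reaches 80% by 10 h (no / yes)
2. the highest excess of right-handed substrate over left-handed substrate among what is left of the two up to 10 h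

- free catalyst is single-handed; left-handed substrate and right-handed substrate are mirror images of each other, charged as a racemate, each of them at the stated concentration
- as a solid, counted per litre of solution: solid reagent
- on the list of suspects stand: partner + catalyst intermediate B -> free catalyst + right-handed product; free catalyst + left-handed substrate <-> catalyst intermediate A; precatalyst <-> free catalyst; solid reagent <-> partner; partner + catalyst intermediate A -> free catalyst + left-handed product; free catalyst + right-handed substrate <-> catalyst intermediate B; left-handed substrate <-> right-handed substrate
- at the start none of the solid reagent is in solution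

We climb a ladder of time scales. On the first rung, as we suppose, the catalyst binds substrate: its charge is 0.250% of the substrates against a scatter of 0.5 percentage points, so no reading shows this step, and we treat it as a pre-equilibrium. The next rung takes hours. In the maple run left-handed product reads 0.9% at 3.00 h and 5.3% at twice that time, so the rate is climbing. Yet at 6.00 h the maple and elm runs read 44.7% and 44.5% left-handed substrate, despite different solid charges.

We therefore let the logarithmic loss of left-handed substrate grow with time squared and with precatalyst. The maple run gives 17.9 h, our lag clock: the time at which that logarithmic loss reaches one at 1.5 mM precatalyst. The birch run, scaled to that precatalyst, reads 18.4 h.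

At 10 h the clock leaves 73.3% of the left-handed substrate. A selectivity factor read from the maple run as 5.04 leaves 94.0% of the right-handed one. Our excess at 10 h is thus 12.4%, less than 80%. Last comes supply: at one partner for each substrate lost, this loss asks 0.0982 M of partner, less than the 0.300 M of solid.

The forecast answers no and 14%, within 10% to 20%, above our figure: “80% is out of reach”.

The flask answers no, and its top is 12.3%.

    partner + catalyst intermediate B → free catalyst + right-handed product (k = 0.350 M⁻¹ min⁻¹)
    free catalyst + left-handed substrate ⇌ catalyst intermediate A (K = 5.10 M⁻¹, k = 9.20 M⁻¹ min⁻¹)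
    precatalyst ⇌ free catalyst (K = 0.460, k = 0.00410 min⁻¹)
    solid reagent ⇌ partner, rate k4*(cs4 - [partner]) while solid is left; crystals form when [partner] > cs4 (solubility = 0.290 M, k = 0.00300 min⁻¹)
    partner + catalyst intermediate A → free catalyst + left-handed product (k = 3.60 M⁻¹ min⁻¹)
    free catalyst + right-handed substrate ⇌ catalyst intermediate B (K = 2.90 M⁻¹, k = 53.0 M⁻¹ min⁻¹)
    left-handed substrate ⇌ right-handed substrate (k = 2.30 × 10⁻⁴ min⁻¹)

Catalyst intermediate B returns to free catalyst and right-handed substrate at 99.7% of its forward turnover. The lag clock put the left-handed substrate at 73.3% of its charge, and the flask keeps 75% unbound. With 3.8 × 10⁻⁴ M of precatalyst the same clock, scaled by the charge, leaves 92.4% of the left-handed substrate at 10 h. That neighbouring flask keeps 93%, and its top is 3.31%.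

All runs stem from a simulated flask on assumed constants; scatter was added.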